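The ten-membered carbocycle is disconnected at C6–C7. The feature exploited lies in the lactone region: C6 carries oxygen and C7 carries the C11(=C13)–C12 unit of the fused α-methylene γ-lactone, a homoallylic alcohol and thus the signature of a [2,3]-Wittig shift. In one operation the key step contracts a 13-membered C6–O–C13 allylic ether to the carbocycle, forms C6–C7, sets C6 and C7 and unveils the C11=C13 methylene. Its precursor is a macrocyclic ether with the C2≡C3/C4=C5 enyne (which acidifies C6), a C1 dioxolane, a C8/C10 acetonide derived from (R)-citramalic acid and silyl ethers on O12 and O15.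

Key step: step 22

Remark (numbering): germacrane numbering of the target is used for all intermediates: C1 ketone, C2=C3, C4=C5, C6 lactone carbinol, C7, C8 ester carbinol, C9, C10; C11 with C12 (lactone carbonyl) and C13 (methylene); C14 methyl on C10; C15 hydroxymethyl on C4.
Remark (olefin descriptor): in ether 33 the C7=C11 double bond is Z by CIP, because the silyloxymethyl arm C12 outranks the ether arm C13; what matters is that C13 is anti and C12 syn to C8.
Remark (end-game order): the lactone is closed (step 24) before the C1 ketone is unveiled (step 25), because a free C6 hydroxyl on the Z-enyne could itself add to C3.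
Remark (ether closure): the ring is closed from the C6 alkoxide and a C13 chloride, since an alkoxide on C13 next to the C12 silyl ether could trigger 1,3-silyl migration and scramble the olefin geometry. The PMB ether is removed before the carbanion step because a benzyl allyl ether would itself rearrange.
Assumption: the (S,S)-TsDPEN ruthenium catalyst is taken to give the 8S carbinol from ynone 12, by analogy with simple alkynyl ketones.

Step 1
Reactants: 1 propargyl alcohol
Product: 3 4-methoxybenzyl propargyl ether, via sodium prop-2-yn-1-olate 2 (not isolated)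
Conditions: NaH, THF, 0 °C; PMBCl, n-Bu4NI (cat.), 0 °C → rt
Reagents that add atoms: 4-methoxybenzyl chloride COc1ccc(CCl)cc1
Why: Williamson etherification of a primary alkoxide with a benzylic chloride, giving an ether that survives the hydride and acetylide steps and is later removed oxidatively.

Step 2
Reactants: 4 (R)-citramalic acid
Product: 5 (R)-2-(2,2,4-trimethyl-5-oxo-1,3-dioxolan-4-yl)acetic acid
Conditions: 2,2-dimethoxypropane, TsOH·H2O (cat.), rt
Reagents that add atoms: 2,2-dimethoxypropane COC(C)(C)OC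
Why: acid-catalysed acetalisation closes the five-membered dioxolanone on the α-hydroxy acid (O10/C1), which differentiates the two carboxyls and leaves the C10 stereocentre untouched.

Step 3
Reactants: 5 dioxolanone acid
Product: 6 (R)-N-methoxy-N-methyl-2-(2,2,4-trimethyl-5-oxo-1,3-dioxolan-4-yl)acetamide
Conditions: MeNHOMe·HCl, EDC·HCl, N-methylmorpholine, CH2Cl2, 0 °C → rt
Reagents that add atoms: N,O-dimethylhydroxylamine hydrochloride CNOC.Cl
Why: carbodiimide amidation of the free C8 acid gives the Weinreb amide, while the hindered dioxolanone should not be aminolysed by this weak nucleophile at 0 °C.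

Step 4
Reactants: 6 Weinreb amide dioxolanone; 7 trimethylsilylacetylene
Product: 9 (R)-3-hydroxy-N-methoxy-N,3-dimethyl-4-oxo-6-(trimethylsilyl)hex-5-ynamide, via lithium (trimethylsilyl)acetylide 8 (not isolated)
Conditions: 7, n-BuLi, THF, −78 °C; then 6, −78 → −50 °C; AcOH, −78 °C
Reagents that add atoms: none
Why: acetylide addition to the activated lactone carbonyl of the dioxolanone should outpace attack on the Weinreb amide at low temperature, and the cyclic lithium hemiketal resists a second addition until the cold acidic quench releases acetone and the α′-hydroxy ynone.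

Step 5
Reactants: 9 α′-hydroxy ynone
Product: 10 (R)-N-methoxy-N-methyl-3-[2-(trimethylsilylethynyl)-1,3-dioxolan-2-yl]-3-(trimethylsilyloxy)butanamide
Conditions: TMSOCH2CH2OTMS (4 equiv), TMSOTf (0.3 equiv), CH2Cl2, −78 → −20 °C; pyridine
Reagents that add atoms: 1,2-bis(trimethylsilyloxy)ethane C[Si](C)(C)OCCO[Si](C)(C)C
Why: Noyori ketalisation converts conjugated ynones into dioxolanes under aprotic conditions without conjugate addition of the glycol, and the same reagent silylates the tertiary C10 hydroxyl.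

Step 6
Reactants: 10 ketal Weinreb amide; 3 4-methoxybenzyl propargyl ether
Product: 12 (R)-1-(4-methoxybenzyloxy)-6-[2-(trimethylsilylethynyl)-1,3-dioxolan-2-yl]-6-(trimethylsilyloxy)hept-2-yn-4-one, via lithium 3-(4-methoxybenzyloxy)prop-1-ynide 11 (not isolated)
Conditions: 3, n-BuLi, THF, −78 °C; then 10, −78 → −10 °C; AcOH
Reagents that add atoms: none
Why: Weinreb ketone synthesis, in which the chelated tetrahedral adduct stops the addition at the C8 ynone and the C10 silyl ether blocks retro-aldol and oxa-Michael pathways.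

Step 7
Reactants: 12 C8 ynone
Product: 13 (4S,6R)-1-(4-methoxybenzyloxy)-6-[2-(trimethylsilylethynyl)-1,3-dioxolan-2-yl]-6-(trimethylsilyloxy)hept-2-yn-4-ol
Conditions: Ru[(S,S)-TsDPEN](p-cymene) (2 mol%), i-PrOH, rt
Reagents that add atoms: none
Why: Noyori asymmetric transfer hydrogenation of an alkynyl ketone, where the alkynyl group takes the role of the aryl group, so the (S,S) catalyst should set 8S under reagent control irrespective of the remote C10 centre.

Step 8
Reactants: 13 propargylic alcohol
Product: 15 (2Z,4S,6R)-2-iodo-1-(4-methoxybenzyloxy)-6-[2-(trimethylsilylethynyl)-1,3-dioxolan-2-yl]-6-(trimethylsilyloxy)hept-2-en-4-ol, via sodium vinylalanate 14 (not isolated)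
Conditions: Red-Al, THF, 0 °C; EtOAc; I2, THF, −78 → −20 °C
Reagents that add atoms: iodine II
Why: hydroxyl-directed trans-hydroalumination delivers hydride to C7 and aluminium to C11 in a five-membered alkoxyalanate, and iodinolysis with retention places iodine on C11 cis to C8, which fixes the C7=C11 geometry for the whole route.

Step 9
Reactants: 15 iodo alcohol
Product: 17 (4R,6S)-6-[(Z)-2-iodo-3-(4-methoxybenzyloxy)prop-1-enyl]-2,2,4-trimethyl-4-[2-(trimethylsilylethynyl)-1,3-dioxolan-2-yl]-1,3-dioxane, via iodo diol 16 (not isolated)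
Conditions: CSA (cat.), MeOH, 0 °C; concentrate; 2,2-dimethoxypropane, acetone, rt
Reagents that add atoms: 2,2-dimethoxypropane COC(C)(C)OC
Why: acidic methanol cleaves the tertiary TMS ether and acetalisation of the resulting syn-1,3-diol closes the six-membered C8/C10 acetonide, while the alkynyl dioxolane, PMB ether and alkenyl iodide are inert to catalytic acid.

Step 10
Reactants: 17 iodo acetonide
Product: 18 methyl ester (C12 as CO2Me on C11 and cis to C8; C13 OPMB; C8/C10 acetonide; C1 dioxolane; C3 TMS)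
Conditions: Pd(PPh3)2Cl2 (5 mol%), CO (1 atm), Et3N, MeOH/DMF, 60 °C
Reagents that add atoms: carbon monoxide [C-]#[O+]; methanol CO
Why: palladium-catalysed alkoxycarbonylation of an alkenyl iodide proceeds with retention of olefin geometry and so installs C12 cis to C8.

Step 11
Reactants: 18 methyl ester
Product: 19 allylic alcohol (C12 as CH2OH cis to C8; C13 OPMB; C8/C10 acetonide; C1 dioxolane; C3 TMS)
Conditions: DIBAL-H (2.5 equiv), CH2Cl2, −78 °C; Rochelle salt
Reagents that add atoms: none
Why: 1,2-reduction of the conjugated ester by DIBAL-H gives the allylic alcohol without touching acetals, ethers or the silylalkyne.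

Step 12
Reactants: 19 allylic alcohol
Product: 20 TBS ether (C12 OTBS cis to C8; C13 OPMB; C8/C10 acetonide; C1 dioxolane; C3 TMS)
Conditions: TBSCl, imidazole, CH2Cl2, 0 °C → rt
Reagents that add atoms: tert-butyldimethylsilyl chloride CC(C)(C)[Si](C)(C)Cl
Why: standard silylation of the only free hydroxyl, a primary allylic one.

Step 13
Reactants: 20 TBS ether
Product: 21 terminal alkyne (C3–H; C12 OTBS; C13 OPMB; C8/C10 acetonide; C1 dioxolane)
Conditions: K2CO3, MeOH, rt
Reagents that add atoms: none
Why: methanolysis of the alkynyl C–Si bond is carried out while C13 is still protected, so no alkoxide sits next to the C12 silyl ether.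

Step 14
Reactants: 21 terminal alkyne
Product: 22 (4R,6S)-4-(2-ethynyl-1,3-dioxolan-2-yl)-6-[(Z)-2-(tert-butyldimethylsilyloxymethyl)-3-hydroxyprop-1-enyl]-2,2,4-trimethyl-1,3-dioxane
Conditions: DDQ, CH2Cl2/pH 7 buffer (10:1), 0 °C
Reagents that add atoms: none
Why: oxidative PMB cleavage frees the C13 alcohol under neutral conditions, so the neighbouring TBS ether cannot migrate.

Step 15
Reactants: 23 2-butyne-1,4-diol
Product: 24 4-(tert-butyldiphenylsilyloxy)but-2-yn-1-ol
Conditions: TBDPSCl (0.33 equiv), imidazole, DMF, 0 °C → rt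
Reagents that add atoms: tert-butyldiphenylsilyl chloride CC(C)(C)[Si](Cl)(c1ccccc1)c1ccccc1
Why: statistical monosilylation with the symmetrical diol in excess.

Step 16
Reactants: 24 monosilyl butynediol
Product: 26 (Z)-4-(tert-butyldiphenylsilyloxy)-3-iodobut-2-en-1-ol, via sodium vinylalanate 25 (not isolated)
Conditions: Red-Al, THF, 0 °C; EtOAc; I2, THF, −78 °C
Reagents that add atoms: iodine II
Why: the free hydroxyl directs trans-hydroalumination so that hydride goes to C5 and iodine ends on C4, cis to C6, which is the geometry needed for the 4,5-olefin.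

Step 17
Reactants: 26 iodo alcohol
Product: 27 (Z)-4-(tert-butyldiphenylsilyloxy)-3-iodo-1-(triethylsilyloxy)but-2-ene
Conditions: TESCl, imidazole, CH2Cl2, 0 °C
Reagents that add atoms: chlorotriethylsilane CC[Si](Cl)(CC)CC
Why: silylation with a TES group that can later be cleaved in the presence of TBS and TBDPS ethers.

Step 18
Reactants: 22 eastern alkyne; 27 iodo TES ether
Product: 28 acyclic enyne (C2≡C3–C4=C5 with C3 cis to C6; C6 OTES; C13 OH; C12 OTBS; C15 OTBDPS; C8/C10 acetonide; C1 dioxolane)
Conditions: Pd(PPh3)2Cl2 (5 mol%), CuI (10 mol%), i-Pr2NH, THF, rt, degassed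
Reagents that add atoms: none
Why: Sonogashira coupling of an alkenyl iodide with a terminal alkyne proceeds with retention of geometry and tolerates the free allylic alcohol.

Step 19
Reactants: 28 acyclic enyne
Product: 30 allylic chloride (C13–Cl; C6 OTES; otherwise as 28), via allylic mesylate 29 (not isolated)
Conditions: MsCl, 2,4,6-collidine, LiCl, DMF, 0 °C
Reagents that add atoms: lithium chloride [Li+].[Cl-]
Why: Collington–Meyers chlorination converts the only free hydroxyl through its mesylate into the primary allylic chloride by SN2 displacement without allylic transposition.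

Step 20
Reactants: 30 allylic chloride
Product: 31 chloro alcohol (C6–OH; C13–Cl; C12 OTBS; C15 OTBDPS; C8/C10 acetonide; C1 dioxolane)
Conditions: HF·pyridine, pyridine, THF, 0 °C
Reagents that add atoms: none
Why: buffered HF·pyridine cleaves the primary TES ether much faster than the TBS and TBDPS ethers and leaves the acetals and the chloride alone.

Step 21
Reactants: 31 chloro alcohol
Product: 33 13-membered cyclic ether (C6–O–C13 ring; 8S and 10R; C13 anti to C8 on C7=C11; C3 cis to C6 on C4=C5; C8/C10 acetonide; C1 dioxolane; C12 OTBS; C15 OTBDPS), via sodium alkoxide 32 (not isolated)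
Conditions: NaH (5 equiv), n-Bu4NI (0.2 equiv), THF, slow addition to 0.003 M, 0 → 45 °C
Reagents that add atoms: none
Why: intramolecular Williamson etherification at high dilution closes the 13-membered ring by SN2 attack of the C6 alkoxide on the C13 allylic chloride, and this alkoxide has no silyl ether within reach and no proton source for addition to the alkyne.

Step 22
Reactants: 33 13-membered cyclic ether
Product: 35 ten-membered enynol (C6–OH; C7 bearing the C11(=C13)–C12 OTBS unit; configuration at C6/C7/C8/C10 as in the target; CIP 6R 7S 8S 10R), via C6-lithio ether 34 (not isolated)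
Conditions: n-BuLi (1.5 equiv), THF, −78 → −40 °C; AcOH, −78 °C
Reagents that add atoms: none
Why: Deprotonation at C6, which is α to the ether oxygen and conjugated through C5=C4 with the C2≡C3 alkyne, gives an α-oxy carbanion that attacks C7 suprafacially through a five-membered envelope transition state (C6–O–C13–C11=C7) while the π bond moves to C11=C13 and O–C13 breaks, i.e. a [2,3]-Wittig rearrangement. The closest known reaction type is the [2,3]-Wittig ring contraction of 13-membered allylic propargylic ethers to ten-membered homoallylic cycloalkynols. The ten-membered carbocycle is closed not by a cyclisation but by contraction: the C6–C7 bond forms across the three-atom O–C13–C11 bridge of the 13-membered ring and expels O and C13 from it. The C6/C7 relationship (H6 anti to H7, as the trans-lactone needs) should follow from the olefin geometry, C13 being anti to C8, with the enyne substituent exo on the envelope; the sense at C7 is set by C8, because A(1,3) strain with the cis C12 arm holds H8 in the olefin plane, puts ring carbon C9 and the tethered C6 carbanion on the same face and leaves the C8–O bond anti to the forming bond. The step needs lithiation at C6 and not at C13, C12 or C15, which the extra enyne conjugation should secure, and [2,3] over [1,2] shift, which the low temperature secures; the cold acetic acid quench keeps the Z-enynol alkoxide from adding to the alkyne. (The 7S label reflects only the lower CIP rank of C6 while O6 is a free hydroxyl.)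

Step 23
Reactants: 35 ten-membered enynol
Product: 36 diol (C6–OH and C12–OH; C15 OTBDPS; C8/C10 acetonide; C1 dioxolane)
Conditions: HF·pyridine, pyridine, THF, 0 °C → rt
Reagents that add atoms: none
Why: buffered HF·pyridine removes the primary TBS ether selectively in the presence of the more robust TBDPS ether and both acetals.

Step 24
Reactants: 36 diol
Product: 39 α-methylene γ-lactone (C6–O–C12(=O) with C11=C13; C15 OTBDPS; C8/C10 acetonide; C1 dioxolane), via enal 37 (not isolated), via lactol 38 (not isolated)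
Conditions: TEMPO (0.2 equiv), PhI(OAc)2 (3 equiv), CH2Cl2, rt
Reagents that add atoms: none
Why: TEMPO/PhI(OAc)2 oxidises the primary allylic alcohol selectively to the enal, which the C6 hydroxyl captures as a lactol that is oxidised on to the lactone, and only the 6,12-lactone can form because O8 is still in the acetonide.

Step 25
Reactants: 39 lactone
Product: 40 dihydroxy ynone lactone (C1 ketone conjugated to C2≡C3; C8–OH; C10–OH; 6,12-lactone; C15 OTBDPS)
Conditions: TFA/H2O (9:1), CH2Cl2, 0 °C → rt
Reagents that add atoms: water O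
Why: aqueous acid hydrolysis removes the acetonide and the alkynyl dioxolane at a stage where O6 is already acylated, the methylene lactone is acid-stable and the primary TBDPS ether should survive.

Step 26
Reactants: 40 dihydroxy ynone lactone
Product: 41 furanone alcohol (15-O-TBDPS-8-O-desmethacryloyl goyazensolide; O10 bridged to C3; C2=C3; C1 ketone; C8–OH)
Conditions: Ph3PAuNTf2 (5 mol%), toluene, rt
Reagents that add atoms: none
Why: gold(I) activation of the ynone triggers 5-endo-dig attack of the C10 hydroxyl at C3 and protodeauration, the known cycloisomerisation of α′-hydroxy ynones to 3(2H)-furanones, whereas the C8 hydroxyl would need a seven-membered ring.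

Step 27
Reactants: 41 furanone alcohol
Product: 42 15-O-TBDPS goyazensolide
Conditions: methacrylic anhydride, Et3N, DMAP (cat.), CH2Cl2, 0 °C → rt
Reagents that add atoms: methacrylic anhydride C=C(C)C(=O)OC(=O)C(C)=C
Why: DMAP-catalysed acylation of the only free hydroxyl, the secondary C8 carbinol.

Step 28
Reactants: 42 15-O-TBDPS goyazensolide
Product: 43 goyazensolide
Conditions: HF·pyridine, THF, 0 °C → rt
Reagents that add atoms: none
Why: acidic fluoride cleaves the primary TBDPS ether without the basic conditions that would endanger the methacrylate, the methylene lactone and the furanone.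

Compound list
1 | propargyl alcohol | C#CCO | starting material
2 | sodium prop-2-yn-1-olate | [Na+].[O-]CC#C | intermediate
3 | 4-methoxybenzyl propargyl ether | C#CCOCc1ccc(OC)cc1 | intermediate
4 | (R)-citramalic acid | C[C@@](O)(CC(=O)O)C(=O)O | starting material
5 | (R)-2-(2,2,4-trimethyl-5-oxo-1,3-dioxolan-4-yl)acetic acid | C[C@@]1(CC(=O)O)C(=O)OC(C)(C)O1 | intermediate
6 | (R)-N-methoxy-N-methyl-2-(2,2,4-trimethyl-5-oxo-1,3-dioxolan-4-yl)acetamide | C[C@@]1(CC(=O)N(C)OC)C(=O)OC(C)(C)O1 | intermediate
7 | trimethylsilylacetylene | C#C[Si](C)(C)C | starting material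
8 | lithium (trimethylsilyl)acetylide | [Li]C#C[Si](C)(C)C | intermediate
9 | (R)-3-hydroxy-N-methoxy-N,3-dimethyl-4-oxo-6-(trimethylsilyl)hex-5-ynamide | C[C@@](O)(CC(=O)N(C)OC)C(=O)C#C[Si](C)(C)C | intermediate
10 | (R)-N-methoxy-N-methyl-3-[2-(trimethylsilylethynyl)-1,3-dioxolan-2-yl]-3-(trimethylsilyloxy)butanamide | C[C@@](O[Si](C)(C)C)(CC(=O)N(C)OC)C1(OCCO1)C#C[Si](C)(C)C | intermediate
11 | lithium 3-(4-methoxybenzyloxy)prop-1-ynide | [Li]C#CCOCc1ccc(OC)cc1 | intermediate
12 | (R)-1-(4-methoxybenzyloxy)-6-[2-(trimethylsilylethynyl)-1,3-dioxolan-2-yl]-6-(trimethylsilyloxy)hept-2-yn-4-one | C[C@@](O[Si](C)(C)C)(CC(=O)C#CCOCc1ccc(OC)cc1)C2(OCCO2)C#C[Si](C)(C)C | intermediate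
13 | (4S,6R)-1-(4-methoxybenzyloxy)-6-[2-(trimethylsilylethynyl)-1,3-dioxolan-2-yl]-6-(trimethylsilyloxy)hept-2-yn-4-ol | C[C@@](O[Si](C)(C)C)(C[C@H](O)C#CCOCc1ccc(OC)cc1)C2(OCCO2)C#C[Si](C)(C)C | intermediate
14 | sodium vinylalanate from 13 (cyclic C8–O–Al–C11 alkoxyalanate) | [Na+].C[C@@](O[Si](C)(C)C)(C[C@@H]1O[Al-](OCCOC)(OCCOC)C(COCc2ccc(OC)cc2)=C1)C3(OCCO3)C#C[Si](C)(C)C | intermediate
15 | (2Z,4S,6R)-2-iodo-1-(4-methoxybenzyloxy)-6-[2-(trimethylsilylethynyl)-1,3-dioxolan-2-yl]-6-(trimethylsilyloxy)hept-2-en-4-ol | C[C@@](O[Si](C)(C)C)(C[C@H](O)/C=C(\I)COCc1ccc(OC)cc1)C2(OCCO2)C#C[Si](C)(C)C | intermediate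
16 | (2Z,4S,6R)-2-iodo-1-(4-methoxybenzyloxy)-6-[2-(trimethylsilylethynyl)-1,3-dioxolan-2-yl]hept-2-ene-4,6-diol | C[C@@](O)(C[C@H](O)/C=C(\I)COCc1ccc(OC)cc1)C2(OCCO2)C#C[Si](C)(C)C | intermediate
17 | (4R,6S)-6-[(Z)-2-iodo-3-(4-methoxybenzyloxy)prop-1-enyl]-2,2,4-trimethyl-4-[2-(trimethylsilylethynyl)-1,3-dioxolan-2-yl]-1,3-dioxane | C[C@@]1(C[C@@H](/C=C(\I)COCc2ccc(OC)cc2)OC(C)(C)O1)C3(OCCO3)C#C[Si](C)(C)C | intermediate
18 | methyl ester: as 17 with CO2Me (C12) in place of iodine, cis to C8 | C[C@@]1(C[C@@H](/C=C(\C(=O)OC)COCc2ccc(OC)cc2)OC(C)(C)O1)C3(OCCO3)C#C[Si](C)(C)C | intermediate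
19 | allylic alcohol: as 18 with C12 as CH2OH | C[C@@]1(C[C@@H](/C=C(\CO)COCc2ccc(OC)cc2)OC(C)(C)O1)C3(OCCO3)C#C[Si](C)(C)C | intermediate
20 | TBS ether: as 19 with C12 OTBS | C[C@@]1(C[C@@H](/C=C(\CO[Si](C)(C)C(C)(C)C)COCc2ccc(OC)cc2)OC(C)(C)O1)C3(OCCO3)C#C[Si](C)(C)C | intermediate
21 | terminal alkyne: as 20 without the alkynyl TMS group | C[C@@]1(C[C@@H](/C=C(\CO[Si](C)(C)C(C)(C)C)COCc2ccc(OC)cc2)OC(C)(C)O1)C3(OCCO3)C#C | intermediate
22 | (4R,6S)-4-(2-ethynyl-1,3-dioxolan-2-yl)-6-[(Z)-2-(tert-butyldimethylsilyloxymethyl)-3-hydroxyprop-1-enyl]-2,2,4-trimethyl-1,3-dioxane | C[C@@]1(C[C@@H](/C=C(\CO[Si](C)(C)C(C)(C)C)CO)OC(C)(C)O1)C2(OCCO2)C#C | intermediate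
23 | 2-butyne-1,4-diol | OCC#CCO | starting material
24 | 4-(tert-butyldiphenylsilyloxy)but-2-yn-1-ol | OCC#CCO[Si](c1ccccc1)(c1ccccc1)C(C)(C)C | intermediate
25 | sodium vinylalanate from 24 (cyclic C6–O–Al–C4 alkoxyalanate) | [Na+].COCCO[Al-]1(OCCOC)OCC=C1CO[Si](c2ccccc2)(c2ccccc2)C(C)(C)C | intermediate
26 | (Z)-4-(tert-butyldiphenylsilyloxy)-3-iodobut-2-en-1-ol | OC/C=C(\I)CO[Si](c1ccccc1)(c1ccccc1)C(C)(C)C | intermediate
27 | (Z)-4-(tert-butyldiphenylsilyloxy)-3-iodo-1-(triethylsilyloxy)but-2-ene | CC[Si](CC)(CC)OC/C=C(\I)CO[Si](c1ccccc1)(c1ccccc1)C(C)(C)C | intermediate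
28 | acyclic enyne: C13 OH, C6 OTES, C12 OTBS, C15 OTBDPS, C8/C10 acetonide, C1 dioxolane; C3 cis to C6; C13 anti to C8 | C[C@@]1(C[C@@H](/C=C(\CO[Si](C)(C)C(C)(C)C)CO)OC(C)(C)O1)C2(OCCO2)C#C/C(CO[Si](c3ccccc3)(c3ccccc3)C(C)(C)C)=C\CO[Si](CC)(CC)CC | intermediate
29 | allylic mesylate: as 28 with C13 OMs | C[C@@]1(C[C@@H](/C=C(\CO[Si](C)(C)C(C)(C)C)COS(C)(=O)=O)OC(C)(C)O1)C2(OCCO2)C#C/C(CO[Si](c3ccccc3)(c3ccccc3)C(C)(C)C)=C\CO[Si](CC)(CC)CC | intermediate
30 | allylic chloride: as 28 with C13 Cl | C[C@@]1(C[C@@H](/C=C(\CO[Si](C)(C)C(C)(C)C)CCl)OC(C)(C)O1)C2(OCCO2)C#C/C(CO[Si](c3ccccc3)(c3ccccc3)C(C)(C)C)=C\CO[Si](CC)(CC)CC | intermediate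
31 | chloro alcohol: as 30 with C6 OH | C[C@@]1(C[C@@H](/C=C(\CO[Si](C)(C)C(C)(C)C)CCl)OC(C)(C)O1)C2(OCCO2)C#C/C(CO[Si](c3ccccc3)(c3ccccc3)C(C)(C)C)=C\CO | intermediate
32 | sodium alkoxide of 31 | C[C@@]1(C[C@@H](/C=C(\CO[Si](C)(C)C(C)(C)C)CCl)OC(C)(C)O1)C2(OCCO2)C#C/C(CO[Si](c3ccccc3)(c3ccccc3)C(C)(C)C)=C\C[O-].[Na+] | intermediate
33 | 13-membered cyclic ether (C6–O–C13; 8S,10R; C8/C10 acetonide; C1 dioxolane; C2≡C3; C12 OTBS; C15 OTBDPS) | O1C/C(CO[Si](C)(C)C(C)(C)C)=C/[C@H]2OC(C)(C)O[C@](C)(C2)C3(OCCO3)C#C/C(CO[Si](c4ccccc4)(c4ccccc4)C(C)(C)C)=C\C1 | intermediate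
34 | C6-lithio derivative of 33 | O1C/C(CO[Si](C)(C)C(C)(C)C)=C/[C@H]2OC(C)(C)O[C@](C)(C2)C3(OCCO3)C#C/C(CO[Si](c4ccccc4)(c4ccccc4)C(C)(C)C)=C\C1[Li] | intermediate
35 | ten-membered enynol (6R,7S,8S,10R; C6 OH; C7 2-propenyl unit with C12 OTBS) | CC1(C)O[C@H]2C[C@@](C)(O1)C3(OCCO3)C#C/C(CO[Si](c4ccccc4)(c4ccccc4)C(C)(C)C)=C\[C@@H](O)[C@@H]2C(=C)CO[Si](C)(C)C(C)(C)C | intermediate
36 | diol: as 35 with C12 OH | CC1(C)O[C@H]2C[C@@](C)(O1)C3(OCCO3)C#C/C(CO[Si](c4ccccc4)(c4ccccc4)C(C)(C)C)=C\[C@@H](O)[C@@H]2C(=C)CO | intermediate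
37 | enal: as 36 with C12 as CHO | CC1(C)O[C@H]2C[C@@](C)(O1)C3(OCCO3)C#C/C(CO[Si](c4ccccc4)(c4ccccc4)C(C)(C)C)=C\[C@@H](O)[C@@H]2C(=C)C=O | intermediate
38 | lactol: C12 hemiacetal closed on O6 | CC1(C)O[C@H]2C[C@@](C)(O1)C3(OCCO3)C#C/C(CO[Si](c4ccccc4)(c4ccccc4)C(C)(C)C)=C\[C@H]5OC(O)C(=C)[C@H]25 | intermediate
39 | α-methylene γ-lactone with C8/C10 acetonide, C1 dioxolane, C15 OTBDPS | CC1(C)O[C@H]2C[C@@](C)(O1)C3(OCCO3)C#C/C(CO[Si](c4ccccc4)(c4ccccc4)C(C)(C)C)=C\[C@H]5OC(=O)C(=C)[C@H]25 | intermediate
40 | dihydroxy ynone lactone (C1 ketone, C8 OH, C10 OH, C15 OTBDPS) | O[C@H]1C[C@@](C)(O)C(=O)C#C/C(CO[Si](c2ccccc2)(c2ccccc2)C(C)(C)C)=C\[C@H]3OC(=O)C(=C)[C@H]13 | intermediate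
41 | furanone alcohol (15-O-TBDPS-8-O-desmethacryloyl goyazensolide) | O[C@H]1C[C@@]2(C)OC(=CC2=O)/C(CO[Si](c3ccccc3)(c3ccccc3)C(C)(C)C)=C\[C@H]2OC(=O)C(=C)[C@H]12 | intermediate
42 | 15-O-TBDPS goyazensolide | C=C(C)C(=O)O[C@H]1C[C@@]2(C)OC(=CC2=O)/C(CO[Si](c3ccccc3)(c3ccccc3)C(C)(C)C)=C\[C@H]2OC(=O)C(=C)[C@H]12 | intermediate
43 | goyazensolide | C=C(C)C(=O)O[C@H]1C[C@@]2(C)OC(=CC2=O)/C(CO)=C\[C@H]2OC(=O)C(=C)[C@H]12 | target

Total step count: 28. Longest linear sequence: 24 steps from (R)-citramalic acid (steps 2–14 and 18–28). Step 1 and steps 15–17 are side branches.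

Steps most likely to fail

Step 22. Lithiation may be unselective among the allylic α-oxy positions, the carbanion may undergo [1,2] shift, or it may approach C7 from the wrong face, so that the C6/C7 configuration is eroded. The fallback forms the same bond by carbonyl allylation instead of a sigmatropic shift. It sets out from chloro alcohol 31: buffered Dess–Martin oxidation of the C6 alcohol would give the (Z)-enynal allylic chloride F1. Treatment with CrCl2 and NaI in THF/DMF at high dilution (intramolecular Nozaki–Hiyama allylation) would turn the C13 chloride into an allylchromium species that adds through its γ-carbon C7 to the C6 aldehyde in a chair transition state. This closes the ten-membered ring with the anti C6/C7 relationship and the C11=C13 methylene, and comes back to the route at 35.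

Step 21. The slow ring closure may lose out to intermolecular alkylation (oligomers) or to addition of the C6 alkoxide to the neighbouring alkyne. The fallback makes the ether bond intermolecularly and closes the ring at C3–C4. It sets out from alcohol 22 and iodo alcohol 26. Appel bromination of 22 (CBr4, PPh3) would give the allylic bromide F2. The sodium alkoxide of 26, which has no alkyne and no silyl ether within reach, would be alkylated by F2 to the acyclic iodo alkyne ether F3. A high-dilution intramolecular Sonogashira coupling (Pd(PPh3)4, CuI, i-Pr2NH, slow addition) would then form the enyne and return to the route at 33.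

Step 25. Cleavage of the hindered, electron-poor alkynyl dioxolane may stay incomplete under conditions mild enough for the rest of the molecule, and forcing acid may ionise the allylic lactone C6–O bond or strip the C15 silyl ether. The fallback cyclises first and hydrolyses afterwards. It sets out from lactone 39: 80% aqueous acetic acid would remove only the acetonide to give the diol dioxolane lactone F4. Cationic gold(I) would then promote 5-endo-dig attack of the C10 hydroxyl on C3 of the alkynyl ketal to give the dihydrofuran spiro-ketal F5. In F5 the ketal is a vinylogous ortho ester and should hydrolyse with PPTS in wet acetone, which comes back to the route at furanone 41 and bypasses 40.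

Further compounds
F1 | step 22 | (Z)-enynal allylic chloride: as 31 with C6 as CHO | C[C@@]1(C[C@@H](/C=C(\CO[Si](C)(C)C(C)(C)C)CCl)OC(C)(C)O1)C2(OCCO2)C#C/C(CO[Si](c3ccccc3)(c3ccccc3)C(C)(C)C)=C\C=O
F2 | step 21 | allylic bromide: as 22 with C13 Br | C[C@@]1(C[C@@H](/C=C(\CO[Si](C)(C)C(C)(C)C)CBr)OC(C)(C)O1)C2(OCCO2)C#C
F3 | step 21 | acyclic iodo alkyne ether: C13–O–C6 ether of F2 and 26 | C[C@@]1(C[C@@H](/C=C(\CO[Si](C)(C)C(C)(C)C)COC/C=C(\I)CO[Si](c3ccccc3)(c3ccccc3)C(C)(C)C)OC(C)(C)O1)C2(OCCO2)C#C
F4 | step 25 | diol dioxolane lactone: as 39 without the acetonide | O[C@H]1C[C@@](C)(O)C2(OCCO2)C#C/C(CO[Si](c3ccccc3)(c3ccccc3)C(C)(C)C)=C\[C@H]4OC(=O)C(=C)[C@H]14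
F5 | step 25 | dihydrofuran spiro-ketal: O10 bridged to C3, C2=C3, C1 still as dioxolane | O[C@H]1C[C@@]2(C)OC(=CC23OCCO3)/C(CO[Si](c4ccccc4)(c4ccccc4)C(C)(C)C)=C\[C@H]5OC(=O)C(=C)[C@H]15
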